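## The problem

Lehualide K is a symmetric dialkyl disulfide: two identical 3,4-dimethoxy-5-methylpyran-2-one rings, each carrying at C6 an unbranched ten-carbon chain (C1' to C10') that ends at sulfur, with the two sulfur atoms bonded to each other. The rings are isolated, neither fused nor bridged, so the task is one fully substituted pyranone, one saturated chain and one S–S bond, the first two needed twice. The molecule has no stereocentre, so nothing has to be set or relayed; the only stereochemical element that can arise on the way is the geometry of a chain alkene, and saturation erases it. The ring raises two questions of position. O1, the C2 carbonyl, the methoxy groups at C3 and C4, the C5 methyl and the C6 chain must be placed without ambiguity, and the oxygen at C4 must be methylated so that the 2-pyranone and not the isomeric 2-methoxy-4-pyranone results. Two groups will not survive rough treatment: the S–S bond is cleaved by hydrides, phosphines, thiolates, organolithium reagents and dissolving metals and poisons heterogeneous hydrogenation catalysts, and the pyranone is a vinylogous ester-lactone that hydroxide, alkoxide or amines open on heating. Sulfur should therefore enter late and afterwards meet only mild, nearly neutral reagents. The enabling feature is that the ten carbons between ring carbon C6 and sulfur carry no functional group, so any carbon–carbon bond of the chain can be made last as an alkene and then saturated; the twofold symmetry lets the same bond, C3'–C4' on one arm and C3''–C4'' on the other, be formed on both arms in one operation around a small disulfide core, and the acidity of a methyl group at C6 supplies the ring-side alkene by a single alkylation.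

## Retrosynthesis

**21 to 19.** The saturated C3'–C4' and C3''–C4'' bonds of lehualide K 21 are taken back to two E double bonds in the tetradehydro precursor 19. The forward reaction must saturate two isolated 1,2-disubstituted alkenes and leave the S–S bond and the four ring double bonds alone. Sulfur rules out hydrogenation over a metal, so a metal-free hydrogen transfer from diimide is required; it passes through the half-reduced 20.

**19 to 12 and 17.** Both C3'=C4' double bonds are cut in the metathesis sense, giving two molecules of butenylpyranone 12 and the diene disulfide 17. A cut one bond nearer the ring would leave a ring-side alkene whose CH2 lies between the ring and the double bond and would slip into conjugation. A cut at C1'=C2' would need an alkene conjugated to the ring, electron-poor and slow in metathesis. Cuts further out lengthen the fragment that needs five steps of ring chemistry. The C3'=C4' cut gives a ring-side alkene that is exactly the product of allylating a C6 methyl group, and a sulfur-side alkene that sits six methylene groups from sulfur, too far for a small chelate to ruthenium. Cutting S–S or C10'–S instead would be sound, but each would carry the whole chain, and in the first case a protected thiol, through the ring synthesis. The forward step is a double cross-metathesis with a ruthenium carbene such as the second-generation Hoveyda–Grubbs catalyst RuCl2(H2IMes)(=CH-C6H4-2-O-i-Pr). It must tolerate a dialkyl disulfide and favour cross- over self-coupling; it proceeds through the mono-coupled 18.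

**17 to 15 and 16, and both to 13.** The S–S bond of 17 is cut heterolytically into a nucleophilic half, oct-7-ene-1-thiol 15, and an electrophilic half, the thiosulfonate 16, in which the same octenylsulfanyl unit carries 4-methylbenzenesulfinate as a leaving group. An oxidative dimerization of 15 would be one step shorter. The cut chosen here forms the S–S bond by substitution instead, so no halogen or other oxidant meets the terminal alkenes and sulfur cannot be over-oxidized. Symmetry removes any concern about disulfide scrambling. Both halves are one C–S disconnection away from commercial 8-bromooct-1-ene 13: the thiol through the isothiouronium salt 14, which avoids dialkyl sulfide formation, and the thiosulfonate by S-alkylation of 4-MeC6H4SO2SK. The forward steps must leave the terminal alkene untouched.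

**12 to 9 and 10.** The C1'–C2' bond is cut, giving 3,4-dimethoxy-5,6-dimethylpyran-2-one 9 and allyl bromide 10. Of the two ring methyl groups only the one at C6 gives an anion delocalized through C5=C6 and C3=C4 into the C2 carbonyl, so the lithio compound 11 forms at the right carbon. The precursor 9 is a small, fully characterizable pyranone on which all ring chemistry can be done before any chain or sulfur is present.

**9 to 8.** The O–CH3 bond at C4 is cut, giving 4-hydroxy-3-methoxy-5,6-dimethylpyran-2-one 8. The forward methylation has to take place on the C4 oxygen and not on the lactone carbonyl oxygen.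

**8 to 7.** The lactone bond O1–C2 is cut, opening the ring to the 3,5-dioxo ester 7. This places every ring substituent by the connectivity of an open chain: the ester carbon becomes C2, the methoxy-bearing carbon C3, the two ketone carbons C4 and C6, and the methyl-bearing carbon C5. The forward reaction is a base-mediated enol lactonization with loss of methanol.

**7 to 4 and 5, and 4 to 1 and 2.** The C5–C6 bond (ring numbering) of 7 is cut to the β-keto ester 4 and the acetyl donor N-methoxy-N-methylacetamide 5, joined through the dianion 6. The C3–C4 bond of 4 is cut to methyl methoxyacetate 1, used as its enolate 3, and propionyl chloride 2. Both are standard enolate acylations, and all four building blocks are simple commercial compounds.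

## Roads not taken

**Alternative 1:** The cut is the ring bond C3–C4, made by a Dieckmann-type closure. The substrate is methyl (Z)-3-(2-methoxyacetoxy)-2-methyl-13-(tritylsulfanyl)tridec-2-enoate A1, the Z enol methoxyacetate of a 2-methyl-3-oxo ester that already carries the complete chain and a trityl-protected sulfur. A hindered lithium silylamide would deprotonate the methoxyacetyl CH2, and the ester enolate would attack the neighbouring methyl ester carbon (6-exo-trig), expelling methoxide to give 4-hydroxy-3-methoxy-5-methyl-6-[10-(tritylsulfanyl)decyl]pyran-2-one A2.
- Merits: every ring atom is fixed by the connectivity of A1; the chain comes whole from an eleven-carbon acid derivative; sulfur is present as a base-stable thioether; no transition metal meets sulfur; nothing is used in excess.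
- Weak points: the enol ester must have the Z geometry, and O-acylation of β-keto ester enolates tends to give both C- and O-acylation and both geometries. The enolate of A1 has other exits, namely E1cB loss of the acyl unit as a ketene and intermolecular acyl transfer. A2 still needs the same site-selective methylation at the C4 oxygen, then detritylation and S–S coupling. The lipophilic chain and the trityl group are carried through all the ring chemistry.
- Comparison: on sulfur tolerance this is the safer road. The chosen plan sets against it a ring synthesis done on a small compound by well-travelled steps, a three-step sulfur fragment from one commercial bromide and a single operation after the coupling. The step counts are similar.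

**Alternative 2:** The cuts are C5–C6 and C6–C1', with C6 supplied by carbon monoxide A5. A zerovalent palladium catalyst would join the squarate-derived 4-chloro-2,3-dimethoxy-4-methylcyclobut-2-en-1-one A3, A5 and the alkenylstannane (E)-tert-butyldimethyl{[10-(tributylstannyl)dec-9-enyl]oxy}silane A4 in a carbonylative Stille coupling at the C–Cl bond. Thermal electrocyclic opening of the four-membered ring and 6π oxa-closure at O1–C2 would then give 6-[(E)-10-(tert-butyldimethylsilyloxy)dec-1-enyl]-3,4-dimethoxy-5-methylpyran-2-one A6.
- Merits: the 3,4-dimethoxy pattern is inherited from the four-membered ring, so the question of which oxygen is methylated never arises. This is a real advantage over the chosen route, which depends on site selectivity in step 4. The assembly is convergent, and sulfur is absent while palladium is at work.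
- Weak points: A3 needs several steps of its own; the coupling uses carbon monoxide under pressure and an organotin reagent. The C1'=C2' bond of A6 is conjugated to the ring and must be reduced without touching it. The silyl ether must then be turned into sulfur by desilylation, activation, thio-substitution, unmasking and S–S coupling, four or five operations after the key step against one in the chosen plan.
- Comparison: the chosen plan is shorter and avoids tin and carbon monoxide. It accepts in exchange the methylation question and the meeting of a ruthenium carbene with a disulfide.

**Alternative 3:** The cuts are C4–C5 and O1–C2 in a [3+3] annulation. The triethylsilyl enol ether triethyl[(13-bromotridec-2-en-3-yl)oxy]silane A7 would be C-acylated at its enol carbon by one acid chloride of methoxymalonyl dichloride A8 and O-acylated by the other, closing the ring as 6-(10-bromodecyl)-4-hydroxy-3-methoxy-5-methylpyran-2-one A9.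
- Merits: the ring is made in one step from an open-chain ketone derivative; the primary bromide is a robust handle that thiourea and thiosulfonate chemistry of the kind used in the chosen route would convert to the disulfide; no metal comes near sulfur.
- Weak points: the ketone behind A7 has a methylene group on each side and no bias between them, so A7 cannot be made by simple enolization. It needs an indirect, regiodefined preparation such as conjugate addition to a vinyl ketone with silyl trapping. A8 is not a shelf reagent and, as an α-alkoxy malonyl chloride, readily loses HCl to a ketene. The HCl set free can desilylate A7 before C-acylation, and the methylation at the C4 oxygen remains.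
- Comparison: after the ring closure this road is about as short as the chosen one and, like alternative 1, avoids the metathesis risk. The chosen plan sets against it commercial reagents throughout and a ring regiochemistry that follows from the order of two enolate acylations and not from the geometry of a hard-to-make enol ether.

Key step: step 9

## Route

Remark on the chemistry: 18, 19 and 20 are drawn and named as E isomers, the expected major geometry. Z isomers formed alongside are carried on, since step 10 removes the distinction. LiN(i-Pr)2 is taken from a purchased solution.

Step 1
Reactants: 1 methyl methoxyacetate; 2 propionyl chloride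
Product: 4 methyl 2-methoxy-3-oxopentanoate, via lithium 1,2-dimethoxyethenolate 3 (not isolated)
Conditions: LiN(i-Pr)2 (2.1 equiv), THF, −78 °C, 1 (2.0 equiv); then 2 (1.0 equiv), −78 → −20 °C; aq. NH4Cl
Reagents that add atoms: none
Why: Crossed Claisen condensation: the lithium enolate 3 is C-acylated by the acid chloride at low temperature, and the second equivalent of 3 takes up the acidic C2 proton of the β-keto ester as it forms, which prevents a second acylation.

Step 2
Reactants: 4 methyl 2-methoxy-3-oxopentanoate; 5 N-methoxy-N-methylacetamide
Product: 7 methyl 2-methoxy-4-methyl-3,5-dioxohexanoate, via dilithium 1,2-dimethoxypenta-1,3-diene-1,3-diolate 6 (not isolated)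
Conditions: LiN(i-Pr)2 (2.2 equiv), THF, −78 → 0 °C; 5 (1.1 equiv), −78 → 0 °C; 1 M HCl
Reagents that add atoms: none
Why: γ-Acylation of a β-keto ester dianion (Weiler dianion chemistry) by a Weinreb amide: C2 is deprotonated first and C4 second, the more basic C4 terminus of 6 attacks the amide, and the ketone is released only on the acid quench, so over-addition and proton transfer to the product are excluded; 7 is a mixture of diastereomers and enol tautomers and is used crude.

Step 3
Reactants: 7 methyl 2-methoxy-4-methyl-3,5-dioxohexanoate
Product: 8 4-hydroxy-3-methoxy-5,6-dimethylpyran-2-one
Conditions: DBU (1.5 equiv), toluene, 80 °C; 1 M HCl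
Reagents that add atoms: none
Why: Base-mediated enol lactonization of a 3,5-dioxo ester: the C5 enol oxygen attacks the methyl ester carbon (6-exo-trig acyl substitution) and methanol is lost; formation of the stabilized, acidic 4-hydroxypyranone drives the closure.

Step 4
Reactants: 8 4-hydroxy-3-methoxy-5,6-dimethylpyran-2-one
Product: 9 3,4-dimethoxy-5,6-dimethylpyran-2-one
Conditions: Me2SO4 (1.5 equiv), K2CO3 (2 equiv), acetone, reflux
Reagents that add atoms: dimethyl sulfate, COS(=O)(=O)OC
Why: O-Alkylation of a vinylogous carboxylic acid: under carbonate in acetone the deprotonated 4-hydroxy-2-pyranone is expected to be methylated mainly at the C4 oxygen, and any isomeric 2-methoxy-4-pyranone is much more polar and should separate on silica.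

Step 5
Reactants: 9 3,4-dimethoxy-5,6-dimethylpyran-2-one; 10 allyl bromide
Product: 12 6-(but-3-enyl)-3,4-dimethoxy-5-methylpyran-2-one, via 6-(lithiomethyl)-3,4-dimethoxy-5-methylpyran-2-one 11 (not isolated)
Conditions: LiN(i-Pr)2 (1.1 equiv), THF, −78 °C; 10 (1.5 equiv), −78 → −40 °C; aq. NH4Cl
Reagents that add atoms: none
Why: Lateral (vinylogous) deprotonation and alkylation: only the C6 methyl gives an anion delocalized through C5=C6 and C3=C4 into the lactone carbonyl, and the extended enolate 11 attacks the reactive allylic bromide through its terminal carbon by SN2, which restores the pyranone.

Step 6
Reactants: 13 8-bromooct-1-ene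
Product: 15 oct-7-ene-1-thiol, via S-(oct-7-enyl)isothiouronium bromide 14 (not isolated)
Conditions: thiourea (1.1 equiv), EtOH, reflux; then 2 M NaOH (aq), reflux, N2; 1 M HCl to pH 3
Reagents that add atoms: thiourea, NC(N)=S
Why: Thiourea route to thiols: SN2 displacement of the primary bromide by the sulfur of thiourea gives the salt 14, and alkaline hydrolysis releases the thiolate and urea; no dialkyl sulfide can form because sulfur stays masked until the hydrolysis.

Step 7
Reactants: 13 8-bromooct-1-ene
Product: 16 S-(oct-7-enyl) 4-methylbenzenesulfonothioate
Conditions: 4-MeC6H4SO2SK (1.2 equiv), DMF, rt → 40 °C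
Reagents that add atoms: potassium 4-methylbenzenesulfonothioate, Cc1ccc(cc1)S(=O)(=O)[S-].[K+]
Why: S-Alkylation of a thiosulfonate salt: the soft terminal sulfur of the 4-methylbenzenethiosulfonate anion displaces the primary bromide by SN2 in a dipolar aprotic solvent, giving the S-alkyl thiosulfonate without touching the terminal alkene.

Step 8
Reactants: 15 oct-7-ene-1-thiol; 16 S-(oct-7-enyl) 4-methylbenzenesulfonothioate
Product: 17 bis(oct-7-enyl) disulfide
Conditions: 15 (1.0 equiv), 16 (1.05 equiv), Et3N (1.1 equiv), CH2Cl2, 0 °C → rt, N2; aq. NaHCO3 wash
Reagents that add atoms: none
Why: Thiol–thiosulfonate coupling (S-sulfenylation of a thiolate): the triethylammonium thiolate of 15 attacks the alkyl-bearing sulfur of 16 and 4-methylbenzenesulfinate, a poor nucleophile, leaves, so the S–S bond forms without any oxidant near the terminal alkenes; the two halves are identical, so disulfide exchange cannot scramble the product.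

Step 9
Reactants: 12 6-(but-3-enyl)-3,4-dimethoxy-5-methylpyran-2-one (6 equiv); 17 bis(oct-7-enyl) disulfide (1 equiv)
Product: 19 (3'E,3''E)-3',4',3'',4''-tetradehydrolehualide K, via 6-[(E)-10-(oct-7-enyldisulfanyl)dec-3-enyl]-3,4-dimethoxy-5-methylpyran-2-one 18 (not isolated)
Conditions: second-generation Hoveyda–Grubbs catalyst RuCl2(H2IMes)(=CH-C6H4-2-O-i-Pr) (10 mol % in two portions), 1,4-benzoquinone (20 mol %), CH2Cl2 (0.1 M in 17), 40 °C, slow argon sparge; unreacted 12 recovered by chromatography
Reagents that add atoms: none
Why: Olefin cross-metathesis by the Chauvin mechanism: the ruthenium benzylidene becomes an alkylidene by [2+2] cycloaddition with a terminal alkene of 12 or 17 and cycloreversion, the alkylidene adds the other partner, and cycloreversion of the ruthenacyclobutane releases the new C3'=C4' alkene and a ruthenium methylidene that carries the chain with loss of ethylene. The closest known reaction type is the cross-metathesis of two unhindered terminal alkenes with this catalyst class, in which a dialkyl disulfide held several methylene groups from the alkene is tolerated in a substrate-dependent way. No ring closes and no stereocentre is formed; the E geometry expected under thermodynamic control does not matter because step 10 removes both double bonds. The selectivity needed is cross- over self-coupling: the two alkenes belong to the same reactive class, so the outcome is statistical and is pushed towards 19 by the excess of 12 and by sweeping out ethylene, while self-metathesis is reversible because the internal alkenes it gives are reopened by the propagating carbene. The reaction passes through the mono-coupled 18, which couples a second time in the same flask. The ring double bonds of 12 are tetrasubstituted and push–pull polarized and do not engage, and the S–S bond lies six methylene groups from each alkene, too far for a small chelate. Any S–S exchange is harmless, since it only interconverts 17, 18 and 19. Benzoquinone suppresses ruthenium hydride species that would move the terminal double bonds and so shorten a chain by one carbon.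

Step 10
Reactants: 19 (3'E,3''E)-3',4',3'',4''-tetradehydrolehualide K
Product: 21 lehualide K, via (3'E)-3',4'-didehydrolehualide K 20 (not isolated)
Conditions: KO2CN=NCO2K (20 equiv), AcOH (40 equiv, slow addition), CH2Cl2–MeOH, rt; second charge if alkene remains
Reagents that add atoms: none
Why: Diimide reduction: HN=NH generated from the azodicarboxylate salt and acetic acid transfers H2 through a concerted six-membered transition state to the unpolarized 1,2-disubstituted alkenes of 19 and then 20; it does not cleave S–S bonds, does not attack the tetrasubstituted conjugated ring double bonds, and needs no metal that sulfur could poison.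

## Compound list

1 | methyl methoxyacetate | COCC(=O)OC | starting material
2 | propionyl chloride | CCC(Cl)=O | starting material
3 | lithium 1,2-dimethoxyethenolate (lithium enolate of 1) | COC=C(OC)O[Li] | intermediate
4 | methyl 2-methoxy-3-oxopentanoate | CCC(=O)C(OC)C(=O)OC | intermediate
5 | N-methoxy-N-methylacetamide | CC(=O)N(C)OC | starting material
6 | dilithium 1,2-dimethoxypenta-1,3-diene-1,3-diolate (dianion of 4) | CC=C(O[Li])C(OC)=C(OC)O[Li] | intermediate
7 | methyl 2-methoxy-4-methyl-3,5-dioxohexanoate (mixture of diastereomers and enol tautomers) | COC(C(=O)OC)C(=O)C(C)C(C)=O | intermediate
8 | 4-hydroxy-3-methoxy-5,6-dimethylpyran-2-one | COc1c(O)c(C)c(C)oc1=O | intermediate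
9 | 3,4-dimethoxy-5,6-dimethylpyran-2-one | COc1c(C)c(C)oc(=O)c1OC | intermediate
10 | allyl bromide | C=CCBr | starting material
11 | 6-(lithiomethyl)-3,4-dimethoxy-5-methylpyran-2-one | COc1c(C)c(C[Li])oc(=O)c1OC | intermediate
12 | 6-(but-3-enyl)-3,4-dimethoxy-5-methylpyran-2-one | COc1c(C)c(CCC=C)oc(=O)c1OC | intermediate
13 | 8-bromooct-1-ene | C=CCCCCCCBr | starting material
14 | S-(oct-7-enyl)isothiouronium bromide | C=CCCCCCCSC(N)=[NH2+].[Br-] | intermediate
15 | oct-7-ene-1-thiol | C=CCCCCCCS | intermediate
16 | S-(oct-7-enyl) 4-methylbenzenesulfonothioate (S-oct-7-enyl p-toluenethiosulfonate) | C=CCCCCCCSS(=O)(=O)c1ccc(C)cc1 | intermediate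
17 | bis(oct-7-enyl) disulfide | C=CCCCCCCSSCCCCCCC=C | intermediate
18 | 6-[(E)-10-(oct-7-enyldisulfanyl)dec-3-enyl]-3,4-dimethoxy-5-methylpyran-2-one | COc1c(C)c(CC/C=C/CCCCCCSSCCCCCCC=C)oc(=O)c1OC | intermediate
19 | (3'E,3''E)-3',4',3'',4''-tetradehydrolehualide K, 6,6'-[(3E,3'E)-disulfanediylbis(dec-3-ene-10,1-diyl)]bis(3,4-dimethoxy-5-methylpyran-2-one) | COc1c(C)c(CC/C=C/CCCCCCSSCCCCCC/C=C/CCc2oc(=O)c(OC)c(OC)c2C)oc(=O)c1OC | intermediate
20 | (3'E)-3',4'-didehydrolehualide K (one arm saturated, one arm still a dec-3-enyl chain) | COc1c(C)c(CC/C=C/CCCCCCSSCCCCCCCCCCc2oc(=O)c(OC)c(OC)c2C)oc(=O)c1OC | intermediate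
21 | lehualide K, 6,6'-[disulfanediylbis(decane-10,1-diyl)]bis(3,4-dimethoxy-5-methylpyran-2-one) | COc1c(C)c(CCCCCCCCCCSSCCCCCCCCCCc2oc(=O)c(OC)c(OC)c2C)oc(=O)c1OC | target

## Step count and risks

Total step count: 10. Longest linear sequence: 7 steps (steps 1, 2, 3, 4, 5, 9, 10); the sulfur fragment takes 3 steps (steps 6 and 7 in parallel from the same bromide, then step 8).

**Step 9 (key step).** The likeliest failures are three. The catalyst may lose activity through coordination of disulfide sulfur to ruthenium. The outcome may be statistical, with self-coupling consuming 12 and coupling stalling after one arm. The terminal double bonds may migrate before metathesis, which would shorten a chain by one carbon and give homologues that are hard to remove. The fallback sets out from 12 and 13 and returns at 21; it masks sulfur as a thioester and forms the S–S bond last. Bromide 13 with KSC(O)CH3 in DMF should give S-(oct-7-enyl) ethanethioate F1. Cross-metathesis of 12 with an excess of this cheap partner, using the same catalyst RuCl2(H2IMes)(=CH-C6H4-2-O-i-Pr), should give 6-[(E)-10-(acetylsulfanyl)dec-3-enyl]-3,4-dimethoxy-5-methylpyran-2-one F2; thioesters are well tolerated, and the costly pyranone is no longer the reagent in excess. Diimide reduction as in step 10 should give 6-[10-(acetylsulfanyl)decyl]-3,4-dimethoxy-5-methylpyran-2-one F3. Brief methanolysis with K2CO3 in degassed MeOH at 0 °C should free 3,4-dimethoxy-5-methyl-6-(10-sulfanyldecyl)pyran-2-one F4, and oxidation of two molecules of F4 with iodine and NaHCO3 in MeOH–CH2Cl2 should couple them to 21; no alkene is present at that stage.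

**Step 4.** The risk is poor site selectivity, that is, methylation at the lactone carbonyl oxygen instead of the C4 oxygen, leading into the 4-pyranone series. The fallback goes from 8 to 9 by a different mechanism, a Mitsunobu methylation (MeOH, PPh3, diisopropyl azodicarboxylate, THF). The electrophile is then an alkoxyphosphonium ion under neutral conditions, which are known to favour 4-O-alkylation of 4-hydroxy-2-pyranones. No new compound is involved.

**Step 5.** The risks are proton exchange between 11 and the product, which leads to a second allylation at C1'; incomplete deprotonation; and addition of the amide base to the lactone carbonyl. The fallback sets out from 4, through its dianion 6, and returns at 12; it installs the butenyl group before the ring exists. Dianion 6 is acylated with N-methoxy-N-methylpent-4-enamide F5 in place of 5, giving methyl 2-methoxy-4-methyl-3,5-dioxonon-8-enoate F6. DBU in toluene as in step 3 closes it to 6-(but-3-enyl)-4-hydroxy-3-methoxy-5-methylpyran-2-one F7, and methylation as in step 4 gives 12. The step count is unchanged, and the site selectivity question of step 4 then applies to F7.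

**Step 2.** The risks are incomplete formation of the dianion, O-acylation, and proton transfer that returns 4. The fallback sets out from 4 and returns at 7; it replaces the strongly basic dianion by a neutral bis-silyl dienol ether. Me3SiCl and Et3N should give methyl 2-methoxy-3-(trimethylsilyloxy)pent-2-enoate F8. LiN(i-Pr)2 and then Me3SiCl at −78 °C should give 1,2-dimethoxy-1,3-bis(trimethylsilyloxy)penta-1,3-diene F9. Acetyl chloride in CH2Cl2 from −78 °C to room temperature acylates such dienes at the terminal carbon (Mukaiyama-type acylation), and aqueous work-up should give 7.

## Further compounds

F1 | step 9 | S-(oct-7-enyl) ethanethioate | CC(=O)SCCCCCCC=C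
F2 | step 9 | 6-[(E)-10-(acetylsulfanyl)dec-3-enyl]-3,4-dimethoxy-5-methylpyran-2-one | COc1c(C)c(CC/C=C/CCCCCCSC(C)=O)oc(=O)c1OC
F3 | step 9 | 6-[10-(acetylsulfanyl)decyl]-3,4-dimethoxy-5-methylpyran-2-one | COc1c(C)c(CCCCCCCCCCSC(C)=O)oc(=O)c1OC
F4 | step 9 | 3,4-dimethoxy-5-methyl-6-(10-sulfanyldecyl)pyran-2-one | COc1c(C)c(CCCCCCCCCCS)oc(=O)c1OC
F0 | step 4 | none | none
F5 | step 5 | N-methoxy-N-methylpent-4-enamide | C=CCCC(=O)N(C)OC
F6 | step 5 | methyl 2-methoxy-4-methyl-3,5-dioxonon-8-enoate | COC(C(=O)OC)C(=O)C(C)C(=O)CCC=C
F7 | step 5 | 6-(but-3-enyl)-4-hydroxy-3-methoxy-5-methylpyran-2-one | COc1c(O)c(C)c(CCC=C)oc1=O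
F8 | step 2 | methyl 2-methoxy-3-(trimethylsilyloxy)pent-2-enoate | CCC(O[Si](C)(C)C)=C(OC)C(=O)OC
F9 | step 2 | 1,2-dimethoxy-1,3-bis(trimethylsilyloxy)penta-1,3-diene | CC=C(O[Si](C)(C)C)C(OC)=C(OC)O[Si](C)(C)C
A1 | alternative 1 | methyl (Z)-3-(2-methoxyacetoxy)-2-methyl-13-(tritylsulfanyl)tridec-2-enoate | COCC(=O)O/C(CCCCCCCCCCSC(c1ccccc1)(c1ccccc1)c1ccccc1)=C(C)\C(=O)OC
A2 | alternative 1 | 4-hydroxy-3-methoxy-5-methyl-6-[10-(tritylsulfanyl)decyl]pyran-2-one | COc1c(O)c(C)c(CCCCCCCCCCSC(c2ccccc2)(c2ccccc2)c2ccccc2)oc1=O
A3 | alternative 2 | 4-chloro-2,3-dimethoxy-4-methylcyclobut-2-en-1-one (racemic) | COC1=C(OC)C(C)(Cl)C1=O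
A4 | alternative 2 | (E)-tert-butyldimethyl{[10-(tributylstannyl)dec-9-enyl]oxy}silane | CCCC[Sn](CCCC)(CCCC)/C=C/CCCCCCCCO[Si](C)(C)C(C)(C)C
A5 | alternative 2 | carbon monoxide | [C-]#[O+]
A6 | alternative 2 | 6-[(E)-10-(tert-butyldimethylsilyloxy)dec-1-enyl]-3,4-dimethoxy-5-methylpyran-2-one | COc1c(C)c(/C=C/CCCCCCCCO[Si](C)(C)C(C)(C)C)oc(=O)c1OC
A7 | alternative 3 | triethyl[(13-bromotridec-2-en-3-yl)oxy]silane (either enol ether geometry) | CC=C(O[Si](CC)(CC)CC)CCCCCCCCCCBr
A8 | alternative 3 | methoxymalonyl dichloride | COC(C(Cl)=O)C(Cl)=O
A9 | alternative 3 | 6-(10-bromodecyl)-4-hydroxy-3-methoxy-5-methylpyran-2-one | COc1c(O)c(C)c(CCCCCCCCCCBr)oc1=O
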